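All runs come from a simulation for an exercise; noise was put on by code.

What stands in Friday's flask at 3.0 min, when its own readings stop at 40.0 s but Thursday's run was read at 3.00 min?

| flask | starting material | other conformer | remark | time |
|---|---|---|---|---|
| Friday's | 0.20 M | 0.050 M | the very flask that is asked about, followed so far |  |
| Thursday's | 0.40 M | 0.050 M | run made earlier |  |
| flask | 0.20 M | 0.0500 M |  | 3.0 min |

- Friday's (time / s: target / %, starting material / %, over-reaction product / %): 10.0: 5, 74, 0; 15.0: 6, 73, 0; 20.0: 10, 70, 1; 30.0: 15, 63, 2; 40.0: 18, 64, 0
- Thursday's (time / min: target / %, starting material / %, over-reaction product / %): 0.250: 7, 79, 0; 0.833: 19, 60, 2; 1.33: 28, 47, 2; 2.00: 38, 36, 8; 3.00: 41, 24, 15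

(readings scatter by 1.5 percentage points)

- target present at 3.0 min, in percent of the starting material and other conformer together charged
- starting material present at 3.0 min, in percent of the starting material and other conformer together charged
- over-reaction product present at 3.0 min, in percent of the starting material and other conformer together charged
- homo dimer present at 3.0 min, in percent of the starting material and other conformer together charged

- in percentages every species weighs as the starting material in it: one homo dimer counts as two
- what was read earlier has a scatter of 1.5 percentage points, one standard deviation

Can Thursday's run stand in for Friday's flask? It can if the steps are first-order and the other conformer stays inert, since the fraction of the starting material in each form at a given time then does not depend on its concentration. Friday's percentages are then Thursday's multiplied by the scale s, the starting material's share of Friday's charge over its share of Thursday's charge: s = 0.900.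

Is that first-order claim more than a hope? Both runs were read at one common time, 15.0 s on Friday and 0.250 min on Thursday. Scaled, Thursday's starting material gives 71.1% against Friday's 73%, and its target gives 6.30% against 6%, with a scatter of 1.5 percentage points. So I accept it.

What does it give? Scaling Thursday's last reading gives target 36.9%, starting material 21.6% and over-reaction product 13.5%.

And the homo dimer, which nobody read? That is the small correction and the weak spot. Thursday's last readings leave 8.89% unaccounted for beyond the other conformer charged. If that is dimer formed at second order in the starting material, its concentration in Friday's flask is a quarter of Thursday's. Friday's total charge is smaller too, so the percentage changes by a factor of 0.450, and I say 4.00%.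

The forecast says 40%, 23%, 13% and 4%, in the order asked, and holds that “Target goes on to over-reaction product”.

The flask gives target 38.2%, starting material 20.2%, over-reaction product 10.9% and homo dimer 2.50%.

    starting material ⇌ other conformer (K = 0.150, k = 0.130 min⁻¹)
    starting material → target (k = 0.370 min⁻¹)
    other conformer → isomer of the product (k = 2.60 min⁻¹)
    other conformer ⇌ third conformer (K = 0.410, k = 13.0 min⁻¹)
    third conformer → third product (k = 2.80 min⁻¹)
    2 other conformer → homo dimer (k = 12.0 M⁻¹ min⁻¹)
    target → over-reaction product (k = 0.140 min⁻¹)

Isomer of the product stands at 19.5%, more than the homo dimer. Against Thursday's last readings, the flask's target is 0.931 of its value and its starting material 0.842, on either side of s.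

Read at 80 s, the same flask stands at the time of Thursday's reading at 1.33 min, and s gives target 25.2% and starting material 42.3%. The computed values are 27.2% and 44.3%.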